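A shortage of partner by its charge is impossible in the spring run. The charge is 120% of the starting material, so starting material is the limiting reagent, yet you see target stop near 46%.

| flask | starting material | partner | protic impurity | temperature | remark | time |
|---|---|---|---|---|---|---|
| spring | 0.17 M | 0.204 M | 0.017 M | 85 °C | run made earlier |  |
| dawn | 0.085 M | 0.204 M | 0.017 M | 96 °C | run made earlier |  |
| dusk | 0.34 M | 0.204 M | 0.017 M | 85 °C | run made earlier |  |
| gamma | 0.17 M (fed, over 20 min) | 0.204 M | 0.0170 M | 90 °C | all else is in the flask from the start; the feed brings no volume worth counting | 6.0 h |
| alpha | 0.17 M (fed, over 80 min) | 0.204 M | 0.0170 M | 90 °C | all else is in the flask from the start; the feed brings no volume worth counting | 6.0 h |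
| beta | 0.17 M | 0.204 M (fed, over 80 min) | 0.0170 M |  | the addition at 50 °C, then warmed to 90 °C; the feed brings no volume worth counting | 6.0 h |
| delta | 0.17 M | 0.204 M (fed, over 80 min) | 0.0170 M | 90 °C | all else is in the flask from the start; the feed brings no volume worth counting | 6.0 h |
| eta | 0.17 M (in portions, 5, over 80 min) | 0.204 M | 0.0170 M | 90 °C | first portion at the start, last at 80 min | 6.0 h |

| run | time / h | target / % |
|---|---|---|
| spring | 0.500 | 15 |
| spring | 1.00 | 20 |
| spring | 1.50 | 24 |
| spring | 2.00 | 36 |
| spring | 2.50 | 40 |
| spring | 3.00 | 44 |
| spring | 4.00 | 46 |
| dawn | 0.500 | 25 |
| dawn | 0.667 | 26 |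
| dawn | 1.00 | 30 |
| dawn | 1.50 | 38 |
| dawn | 2.50 | 48 |
| dawn | 4.00 | 53 |
| dawn | 6.00 | 57 |
| dusk | 0.833 | 20 |
| dusk | 1.50 | 26 |
| dusk | 2.50 | 34 |
| dusk | 3.00 | 40 |
| dusk | 4.00 | 44 |
| dusk | 5.00 | 45 |
| dusk | 6.00 | 41 |

(scatter of a reading: 2 percentage points)

- a reading or a percentage of target counts all its forms, free or not

- which flask leads in amount of target, in percent of the starting material charged ("all alike" within 1.5 percentage points) (gamma / alpha / beta / delta / eta / all alike)
- how much target is there at the end, in percent of the starting material charged: gamma
- how much target is there at the end, in percent of the starting material charged: alpha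
- how much target is there at the end, in percent of the starting material charged: beta
- how much target is there at the end, in percent of the starting material charged: delta
- how much target is there at the end, in percent of the starting material charged: eta

So reckon what the partner achieves. Spring gives 38.3%, its partner yield: target made, free or bound, per partner charged. Dusk, at the same temperature with twice the starting material, gives 75.0%, which is twice the spring yield. I therefore read the partner yield as rising with starting material per partner.

Target as a percentage of starting material then barely moves from spring to dusk: 46% against 45%. Dawn reads higher, but it differs from spring in charge as well as temperature, and these runs do not part the two. As a rough estimate, I still interpolate between spring and dawn by temperature to 90 °C. That gives a reference of 51.0% with the charges in from the start.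

A feed of 80 min covers 44.4% of the 3.00 h spring needs to flatten. Over that window, alpha has on average received 0.0850 M. Halving the yield there gives alpha 39.7%.

The halving is the weak link, since it comes from a doubling at 85 °C. Dawn, at 0.085 M and hotter, reads 23.8%, so I take the penalty as 38.0%, with charge and temperature again unparted. Now alpha comes to 42.4%, and I put eta beside it. Gamma, with its shorter window, comes to 48.8%. Delta is the mirror case, with more starting material per partner during the feed, so it comes to 59.6%. I leave beta, fed cold, at the reference. I commit to delta leading.

The forecast differs: it puts alpha first, with gamma 49%, alpha 53%, beta 47%, delta 44% and eta 52%, on the ground that “Feeding partner leaves starting material waiting with little partner”.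

The flasks give gamma 54.6%, alpha 49.8%, beta 54.0%, delta 56.8% and eta 49.7%, so delta leads.

    starting material + protic impurity → quenched substrate (k = 210 M⁻¹ h⁻¹, Ea = 57.0 kJ mol⁻¹)
    starting material + partner → target, rate k2*[starting material]*[partner]^0.5 (k = 1.00 M⁻⁰·⁵ h⁻¹, Ea = 66.0 kJ mol⁻¹)
    starting material + target ⇌ idle adduct, settled at all times (K = 7.10 M⁻¹, ΔH = −12.0 kJ mol⁻¹)
    partner → decomposed reagent (k = 0.320 h⁻¹, Ea = 127 kJ mol⁻¹)
    (constants at 90 °C)

Delta's partner yield is 47.3%, above alpha's 41.5%; spring read 38.3%. The neighbour of eta takes 0.051 M of partner, which puts 4.00 times as much starting material behind each partner. Its charge covers 30.0% of the starting material. Its partner yield comes to 61.6%, above eta's 41.4%. In that neighbour, at 6.00 h, partner stands at 0%, target at 18.5%, and starting material at 63.5%.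

(Readings and results are calculated on assumed constants, noise included.)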